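The rate constants are invented.

Take each flask below and bound its product from two sides: by the equilibrium it can reach and by the speed at which it can get there.

    starting material ⇌ intermediate A (K1 = 0.19, k1 = 0.054 s⁻¹, Ea1 = 86.0 kJ mol⁻¹, ΔH1 = 6.00 kJ mol⁻¹)
    starting material → intermediate B (k2 = 0.031 s⁻¹, Ea2 = 69.0 kJ mol⁻¹)
    partner + intermediate B ⇌ product (K3 = 110 M⁻¹, k3 = 2.0 M⁻¹ s⁻¹, Ea3 = 50.0 kJ mol⁻¹, ΔH3 = −62.0 kJ mol⁻¹)
    starting material + protic impurity → quenched substrate (k4 = 9.5 M⁻¹ s⁻¹, Ea4 = 41.0 kJ mol⁻¹)
    (constants at 20 °C)

in all of them: starting material 10 mM; partner 9.00 mM; protic impurity 1.00 mM; time 50 s

| run | temperature |
|---|---|
| teal | 70 °C |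
| amber | 45 °C |
| green | 20 °C |

- all constants are for 20 °C and move with temperature by the activation energies and enthalpies

1. the best flask by amount of product, in percent of the starting material charged; "all alike" if 1.5 percentage points covers them all (teal / amber / green / all alike)
2. amount of product at the end, in percent of the starting material charged, teal
3. amount of product at the end, in percent of the starting material charged, amber
4. amount of product at the end, in percent of the starting material charged, green

I froze the partner at its charge and reckoned, for green at 20 °C, ρ = 0.990, where ρ is the binding ratio, the equilibrium constant of the product step times the partner concentration, that is, product over intermediate B once binding has relaxed. My first extreme put the whole charge into intermediate B with binding relaxed, so that product took the share ρ/(1+ρ), which was 49.7 % for green. Teal, with its constant of 2.70 M⁻¹, had ρ = 0.0243 and a share of 2.37 %. For amber, midway in degrees, I took the geometric mean of the two ratios, ρ = 0.155, and a share of 13.4 %.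

My second extreme, worked for green, struck out the way back from product and the quench. Intermediate A returned at 0.284 s⁻¹, faster than intermediate B formed at 0.031 s⁻¹, so I treated it as a pre-equilibrium and got a supply rate a = 0.0261 s⁻¹. Capture by the frozen partner ran at b = 0.0180 s⁻¹. Two first-order steps in a row then gave 29.2 % at 50 s, below green's equilibrium share, which marked green as under kinetic control. Positive activation energies speed the hotter flasks, so I placed those under thermodynamic control. Quenching and the falling partner subtract from both extremes, and the way back from product subtracts from green's second one as well, so I committed to teal under its 2.37 %, amber under its 13.4 % and green under its 29.2 %, and, as a judgement and not a proof, since these were upper limits, to green as best.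

The forecast named green, with 2.2 % for teal, 9.9 % for amber and 18.9 % for green, reasoning that “heat strongly penalises product”.

The simulation gave 2.22 % for teal, 9.93 % for amber and 18.7 % for green, so the best flask was green.

The way back from product is the main reason teal stayed low: struck out, teal rose from 2.22 % to 87.5 %. At the end of teal, product over intermediate B stood at 0.0237, and ρ reckoned with the partner left in teal came to 0.0237. For the neighbour, a flask like amber kept at 20 °C and so with the charges and temperature of green, ρ returned to 0.990 and the equilibrium share to 49.7 %. The run gave 18.7 %, with 20 % of that neighbour's starting material still there.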